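**Retrosynthetic overview**
- The butyrolactone is closed last: a primary alcohol opens a cis-2-tert-butyl-1,3-dioxolan-4-one by translactonisation, which also frees the tertiary C3–OH.
- The quaternary C3 is disconnected at its benzylic C–C bond: aldol addition of the dioxolanone lithium enolate to O-benzylvanillin, anti to tert-butyl. The aldol oxygen is stored as a benzylic spirolactone and removed by hydrogenolysis.
- The dioxolanone comes from (2R,3S)-3-benzylmalic acid and pivalaldehyde. Its C4–benzyl bond comes from anti alkylation of the diethyl (R)-malate dianion with the benzyl bromide made from the same aldehyde.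
- Ring order: dioxolanone (auxiliary ring, step 6), spiro γ-lactone (temporary, step 7, opened in step 8), butyrolactone of the target (step 9).

Assumption: (R)-malic acid (D-malic acid) and 4-(benzyloxy)-3-methoxybenzaldehyde are taken as cheap catalogue chemicals, and the aldol carbinol centre, which is deleted in step 8, is carried as an epimer mixture.

**Step 1**
Reactants: 1 (R)-malic acid
Product: 2 diethyl (R)-malate
Conditions: EtOH, H2SO4 (cat.), reflux
Reagents that add atoms: ethanol, CCO
Why: Fischer esterification; the carbinol stereocentre is not involved and stays (R).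

**Step 2**
Reactants: 3 4-(benzyloxy)-3-methoxybenzaldehyde (O-benzylvanillin)
Product: 4 [4-(benzyloxy)-3-methoxyphenyl]methanol
Conditions: NaBH4, MeOH, 0 °C
Reagents that add atoms: none
Why: Borohydride reduction of an aryl aldehyde to the benzylic alcohol; the benzyl ether is inert.

**Step 3**
Reactants: 4 [4-(benzyloxy)-3-methoxyphenyl]methanol
Product: 5 4-(benzyloxy)-3-methoxybenzyl bromide
Conditions: PBr3 (0.4 equiv), Et2O, 0 °C; used at once
Reagents that add atoms: phosphorus tribromide, BrP(Br)Br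
Why: Bromination of an electron-rich benzylic alcohol through its phosphite ester (SN2 by bromide); the labile bromide is not stored.

**Step 4**
Reactants: 2 diethyl (R)-malate; 5 4-(benzyloxy)-3-methoxybenzyl bromide
Product: 7 diethyl (2R,3S)-2-hydroxy-3-[4-(benzyloxy)-3-methoxybenzyl]succinate, via dilithium alkoxide enolate 6 (not isolated)
Conditions: LiN(SiMe3)2 (2.1 equiv), THF, −78 → −20 °C; 5, −78 → −5 °C; AcOH
Reagents that add atoms: none
Why: Fráter–Seebach alkylation, in which the lithium-chelated alkoxide enolate is benzylated anti to the ester group on the alkoxide carbon, setting C3 as (S) (about 9:1; the minor syn isomer is removed by chromatography and by crystallisation of 9); this carbon becomes C4 (R) of the target.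

**Step 5**
Reactants: 7 diethyl (2R,3S)-2-hydroxy-3-[4-(benzyloxy)-3-methoxybenzyl]succinate
Product: 8 (2R,3S)-2-hydroxy-3-[4-(benzyloxy)-3-methoxybenzyl]succinic acid
Conditions: KOH (3 equiv), EtOH/H2O, 0 °C → rt; then 1 M HCl to pH 2
Reagents that add atoms: potassium hydroxide, [K+].[OH-]
Why: Saponification of both esters under mild conditions in which the carboxylate-flanked C3–H is not epimerised.

**Step 6**
Reactants: 8 (2R,3S)-2-hydroxy-3-[4-(benzyloxy)-3-methoxybenzyl]succinic acid
Product: 9 (2S)-3-[4-(benzyloxy)-3-methoxyphenyl]-2-[(2R,4R)-2-tert-butyl-5-oxo-1,3-dioxolan-4-yl]propanoic acid (cis-dioxolanone)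
Conditions: t-BuCHO (3 equiv), TsOH·H2O (cat.), CH2Cl2/pentane, reflux, Dean–Stark; recrystallise
Reagents that add atoms: pivalaldehyde, CC(C)(C)C=O
Why: Acid-catalysed acetalisation under equilibrating conditions gives the five-membered dioxolanone of the α-hydroxy acid with tert-butyl cis to the side chain, so the carbinol centre dictates the (R) acetal centre (first half of Seebach's self-regeneration of stereocentres).

**Step 7**
Reactants: 9 (2S)-3-[4-(benzyloxy)-3-methoxyphenyl]-2-[(2R,4R)-2-tert-butyl-5-oxo-1,3-dioxolan-4-yl]propanoic acid; 3 4-(benzyloxy)-3-methoxybenzaldehyde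
Product: 12 spirolactone (2R,5S,9S)-9-[4-(benzyloxy)-3-methoxybenzyl]-6-[4-(benzyloxy)-3-methoxyphenyl]-2-tert-butyl-1,3,7-trioxaspiro[4.4]nonane-4,8-dione (both C6 epimers), via dilithium carboxylate enolate 10 (not isolated), via aldol hydroxy acid 11 (not isolated)
Conditions: LiN(SiMe3)2 (2.2 equiv), THF, −78 °C; 3 (1.2 equiv), −78 °C; AcOH; then EDC·HCl, DMAP (cat.), CH2Cl2, 0 °C → rt
Reagents that add atoms: none
Why: Intermolecular aldol addition of the dioxolanone lithium enolate to the aldehyde from the face opposite tert-butyl, so the new C–C bond replaces the former C–H and fixes the quaternary carbon (C3, R, in the target); the carbinol centre forms as a mixture, and the Steglich-type lactonisation stores the aldol as a neutral benzylic lactone that cannot undergo retro-aldol.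

**Step 8**
Reactants: 12 spirolactone (both C6 epimers)
Product: 13 (2S)-2-[(2R,4R)-2-tert-butyl-4-(4-hydroxy-3-methoxybenzyl)-5-oxo-1,3-dioxolan-4-yl]-3-(4-hydroxy-3-methoxyphenyl)propanoic acid
Conditions: H2 (4 atm), Pd(OH)2/C, EtOAc/AcOH (4:1), 40 °C
Reagents that add atoms: none
Why: Palladium-catalysed hydrogenolysis cleaves both benzyl ethers and the benzylic ester C–O bond of the lactone, which deletes the unwanted oxygen with its stereocentre and frees the acid; the non-benzylic quaternary and acetal C–O bonds are untouched.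

**Step 9**
Reactants: 13 (2S)-2-[(2R,4R)-2-tert-butyl-4-(4-hydroxy-3-methoxybenzyl)-5-oxo-1,3-dioxolan-4-yl]-3-(4-hydroxy-3-methoxyphenyl)propanoic acid
Product: 15 (+)-nortrachelogenin, via primary alcohol 14 (not isolated)
Conditions: BH3·SMe2 (5 equiv), THF, 0 °C → rt; MeOH; then 1 M HCl, THF, rt
Reagents that add atoms: none
Why: Borane reduces the free carboxylic acid much faster than the dioxolanone carbonyl, and the new primary alcohol then opens the dioxolanone by acid-catalysed translactonisation with loss of pivalaldehyde, giving the γ-lactone and the tertiary alcohol with both stereocentres unchanged.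

**Compound list**
1 | (R)-malic acid, (2R)-2-hydroxybutanedioic acid | OC(=O)C[C@@H](O)C(=O)O | starting material
2 | diethyl (R)-malate | CCOC(=O)C[C@@H](O)C(=O)OCC | intermediate
3 | 4-(benzyloxy)-3-methoxybenzaldehyde | COc1cc(C=O)ccc1OCc1ccccc1 | starting material
4 | [4-(benzyloxy)-3-methoxyphenyl]methanol | COc1cc(CO)ccc1OCc1ccccc1 | intermediate
5 | 4-(benzyloxy)-3-methoxybenzyl bromide | COc1cc(CBr)ccc1OCc1ccccc1 | intermediate
6 | dilithium alkoxide enolate of diethyl (R)-malate | [Li+].[Li+].CCOC([O-])=C[C@@H]([O-])C(=O)OCC | intermediate (not isolated)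
7 | diethyl (2R,3S)-2-hydroxy-3-[4-(benzyloxy)-3-methoxybenzyl]succinate | CCOC(=O)[C@@H](Cc1ccc(OCc2ccccc2)c(OC)c1)[C@@H](O)C(=O)OCC | intermediate
8 | (2R,3S)-2-hydroxy-3-[4-(benzyloxy)-3-methoxybenzyl]succinic acid | OC(=O)[C@@H](Cc1ccc(OCc2ccccc2)c(OC)c1)[C@@H](O)C(=O)O | intermediate
9 | (2S)-3-[4-(benzyloxy)-3-methoxyphenyl]-2-[(2R,4R)-2-tert-butyl-5-oxo-1,3-dioxolan-4-yl]propanoic acid | OC(=O)[C@@H](Cc1ccc(OCc2ccccc2)c(OC)c1)[C@H]1O[C@@H](C(C)(C)C)OC1=O | intermediate
10 | dilithium carboxylate enolate of 9 | [Li+].[Li+].[O-]C(=O)[C@@H](Cc1ccc(OCc2ccccc2)c(OC)c1)C1=C([O-])O[C@H](C(C)(C)C)O1 | intermediate (not isolated)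
11 | (2S)-3-[4-(benzyloxy)-3-methoxyphenyl]-2-[(2R,4S)-4-{[4-(benzyloxy)-3-methoxyphenyl](hydroxy)methyl}-2-tert-butyl-5-oxo-1,3-dioxolan-4-yl]propanoic acid (both carbinol epimers) | OC(=O)[C@@H](Cc1ccc(OCc2ccccc2)c(OC)c1)[C@@]1(C(O)c2ccc(OCc3ccccc3)c(OC)c2)O[C@@H](C(C)(C)C)OC1=O | intermediate (not isolated)
12 | (2R,5S,9S)-9-[4-(benzyloxy)-3-methoxybenzyl]-6-[4-(benzyloxy)-3-methoxyphenyl]-2-tert-butyl-1,3,7-trioxaspiro[4.4]nonane-4,8-dione (both C6 epimers) | O=C1OC(c3ccc(OCc4ccccc4)c(OC)c3)[C@@]2(O[C@@H](C(C)(C)C)OC2=O)[C@@H]1Cc1ccc(OCc2ccccc2)c(OC)c1 | intermediate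
13 | (2S)-2-[(2R,4R)-2-tert-butyl-4-(4-hydroxy-3-methoxybenzyl)-5-oxo-1,3-dioxolan-4-yl]-3-(4-hydroxy-3-methoxyphenyl)propanoic acid | OC(=O)[C@@H](Cc1ccc(O)c(OC)c1)[C@@]1(Cc2ccc(O)c(OC)c2)O[C@@H](C(C)(C)C)OC1=O | intermediate
14 | (2R,5R)-2-tert-butyl-5-(4-hydroxy-3-methoxybenzyl)-5-[(2R)-1-hydroxy-3-(4-hydroxy-3-methoxyphenyl)propan-2-yl]-1,3-dioxolan-4-one | OC[C@@H](Cc1ccc(O)c(OC)c1)[C@@]1(Cc2ccc(O)c(OC)c2)O[C@@H](C(C)(C)C)OC1=O | intermediate (not isolated)
15 | (+)-nortrachelogenin, (3R,4R)-3-hydroxy-3,4-bis(4-hydroxy-3-methoxybenzyl)dihydrofuran-2(3H)-one | COc1cc(C[C@@H]2COC(=O)[C@@]2(O)Cc2ccc(O)c(OC)c2)ccc1O | target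

**Totals**
Total step count: 9.
Longest linear sequence: 8 steps (3 → 4 → 5 → 7 → 8 → 9 → 12 → 13 → 15).

**Steps most likely to fail, with fallbacks**

Step 7, the aldol on the hindered dianion followed by lactonisation, is the least precedented step. If enolate 10 does not add cleanly to aldehyde 3 (retro-aldol or low conversion), the benzyl group is introduced without oxygen by SN2 alkylation. Setting out from 9, the same dianion is treated with bromide 5 (LiN(SiMe3)2, THF, −78 °C), again anti to tert-butyl. This gives (2S)-3-[4-(benzyloxy)-3-methoxyphenyl]-2-[(2R,4R)-4-[4-(benzyloxy)-3-methoxybenzyl]-2-tert-butyl-5-oxo-1,3-dioxolan-4-yl]propanoic acid F1. H2 over Pd/C in EtOAc then removes both benzyl ethers, and the sequence comes back to the route at 13.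

Step 8, the hydrogenolysis of the benzylic lactone C–O bond next to a quaternary carbon, may stop after loss of the benzyl ethers. The bond is then cut by ionic instead of catalytic hydrogenation. Setting out from 12, H2 over Pd/C in EtOAc at room temperature gives the bisphenol spirolactone (2R,5S,9S)-2-tert-butyl-9-(4-hydroxy-3-methoxybenzyl)-6-(4-hydroxy-3-methoxyphenyl)-1,3,7-trioxaspiro[4.4]nonane-4,8-dione F2. Et3SiH (excess) and CF3CO2H in CH2Cl2 at −20 → 0 °C ionise the para-hydroxybenzylic C–O bond and deliver hydride to the cation; the large excess of silane is there to outrun Friedel–Crafts closure onto the other ring. The sequence comes back to the route at 13.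

Step 9, the borane reduction, could also attack the dioxolanone carbonyl. The acid is then activated selectively instead. Setting out from 13, 1,1'-carbonyldiimidazole in THF at room temperature gives the acyl imidazolide (2R,5R)-2-tert-butyl-5-(4-hydroxy-3-methoxybenzyl)-5-[(2S)-3-(4-hydroxy-3-methoxyphenyl)-1-(1H-imidazol-1-yl)-1-oxopropan-2-yl]-1,3-dioxolan-4-one F3. NaBH4 in THF/H2O at 0 °C reduces it to the primary alcohol, coming back to the route at 14, which is lactonised to 15 with 1 M HCl as before.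

**Further compounds**
F1 | step 7 | (2S)-3-[4-(benzyloxy)-3-methoxyphenyl]-2-[(2R,4R)-4-[4-(benzyloxy)-3-methoxybenzyl]-2-tert-butyl-5-oxo-1,3-dioxolan-4-yl]propanoic acid | OC(=O)[C@@H](Cc1ccc(OCc2ccccc2)c(OC)c1)[C@@]1(Cc2ccc(OCc3ccccc3)c(OC)c2)O[C@@H](C(C)(C)C)OC1=O
F2 | step 8 | (2R,5S,9S)-2-tert-butyl-9-(4-hydroxy-3-methoxybenzyl)-6-(4-hydroxy-3-methoxyphenyl)-1,3,7-trioxaspiro[4.4]nonane-4,8-dione (both C6 epimers) | O=C1OC(c3ccc(O)c(OC)c3)[C@@]2(O[C@@H](C(C)(C)C)OC2=O)[C@@H]1Cc1ccc(O)c(OC)c1
F3 | step 9 | (2R,5R)-2-tert-butyl-5-(4-hydroxy-3-methoxybenzyl)-5-[(2S)-3-(4-hydroxy-3-methoxyphenyl)-1-(1H-imidazol-1-yl)-1-oxopropan-2-yl]-1,3-dioxolan-4-one | O=C(n1ccnc1)[C@@H](Cc1ccc(O)c(OC)c1)[C@@]1(Cc2ccc(O)c(OC)c2)O[C@@H](C(C)(C)C)OC1=O
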